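The coupling partner is the reagent we count in theta, the flask asked about, followed up to its last reading and now offered remedies.

| flask | starting material | second substrate | coupling partner | free catalyst | temperature | remark | time |
|---|---|---|---|---|---|---|---|
| theta | 0.0010 M | 1 equiv | 1.1 equiv | 15 mol% | 35 °C | the very flask that is asked about, followed so far |  |
| eta | 0.0010 M | 1 equiv | 1.1 equiv | 15 mol% | 41 °C | run made earlier |  |
| flask | 0.0010 M | 1.00 equiv | 1.10 equiv | 15 mol% | 35 °C |  | 40 min |

| run | time / min | target / % | starting material / % |
|---|---|---|---|
| theta | 2.50 | 10.8 | 86.8 |
| theta | 4.00 | 15.2 | 82.9 |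
| theta | 6.00 | 18.3 | 80.7 |
| theta | 10.0 | 20.0 | 77.1 |
| theta | 15.0 | 22.1 | 76.2 |
| theta | 20.0 | 22.1 | 76.0 |
| theta | 30.0 | 22.8 | 75.0 |
| eta | 2.50 | 12.8 | 85.7 |
| eta | 4.00 | 16.3 | 81.2 |
| eta | 6.00 | 19.1 | 77.8 |
| eta | 10.0 | 20.9 | 75.3 |
| eta | 15.0 | 21.6 | 73.8 |
| eta | 20.0 | 21.8 | 74.4 |
| eta | 30.0 | 20.7 | 75.3 |

(standard deviation of a reading: 0.5 percentage points)

1. target, in percent of the starting material first charged, at 40 min
2. the remedy with the largest gain of target, or "none" below 2 percentage points (Sunday's / Tuesday's / Thursday's / Saturday's / Monday's / none)
3. target present, with what was taken out counted in, in percent of the starting material first charged, after Sunday's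
4. target present, with what was taken out counted in, in percent of the starting material first charged, after Tuesday's

- Sunday's: at 40 min add coupling partner, 100% of the amount charged, then wait 80 min
- Tuesday's: at 40 min raise the temperature by 25 K, then wait 80 min
- Thursday's: at 40 min add free catalyst, 50.0% of the amount charged, then wait 80 min
- Saturday's: change nothing and wait 80 min more
- Monday's: at 40 min take out 90% of the target then present, then wait 80 min

- target that was removed still counts
- the numbers in the tables scatter by 0.5 percentage points (one standard deviation)
- additions bring no volume worth counting

The readings form a ladder of time scales. On the first rung, theta has reached 10.8% target by 2.50 min, about half of its last reading. On the next rung, the target stands at 22.1% by 15.0 min and then barely moves, while starting material stays near 75.0%. On the last rung, eta goes from 21.8% to 20.7% over its last interval, against a scatter of 0.5 percentage points per reading, so a slow loss of target can be neither claimed nor excluded. For 40 min we therefore expect about 22.3%.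

What stopped theta? We assume that each turnover costs one coupling partner, that second substrate competes for it, and that theta stopped when its charge of 1.10 equiv was used. Our quantity is the spare partner: partner charged minus second substrate charged, in equivalents of starting material, which is what starting material can still get once second substrate has been served in full. For theta it is 0.100 equiv. The reading shows 25.0% of starting material consumed, more than that, so on this assumption second substrate was not fully served at the stall.

On this assumption, control changes hands where spare partner crosses the starting material charge of 1 equivalent: below it, coupling partner is the limiting reagent, and above it, starting material is. Sunday's addition lifts spare partner to 1.20 equiv, past that crossing. We therefore pick Sunday's and expect a ceiling near 97.8%. The other remedies leave spare partner unchanged, so we expect no gain from them, and for Tuesday's we carry 22.3% as an upper figure.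

The forecast differs: it gave 22.6% now, chose Thursday's, and put 22.8% after Sunday's and 22.6% after Tuesday's, reading the stall as “most likely the catalyst dying”.

The flask gives 22.0% at 40 min, and the best remedy is Sunday's, with 90.3% after it and 2.83% after Tuesday's.

    starting material + free catalyst ⇌ catalyst intermediate A (K = 710 M⁻¹, k = 206 M⁻¹ s⁻¹, Ea = 39.0 kJ mol⁻¹, ΔH = 1.00 kJ mol⁻¹)
    coupling partner + catalyst intermediate A → free catalyst + target (k = 45.2 M⁻¹ s⁻¹, Ea = 35.0 kJ mol⁻¹)
    second substrate + free catalyst ⇌ catalyst intermediate B (K = 30500 M⁻¹, k = 163 M⁻¹ s⁻¹, Ea = 52.0 kJ mol⁻¹, ΔH = −30.0 kJ mol⁻¹)
    coupling partner + catalyst intermediate B → free catalyst + second product (k = 37.6 M⁻¹ s⁻¹, Ea = 47.0 kJ mol⁻¹)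
    target → over-reaction product (k = 2.03 × 10⁻⁵ s⁻¹, Ea = 104 kJ mol⁻¹)
    (constants at 35 °C)

Coupling partner stands at 0% at 40.0 min in this flask, whose spare partner is 0.100 equiv, with second substrate at 5.28%. The neighbouring flask is charged with 0.400 equiv of second substrate, which makes its spare partner 0.700 equiv. That is below the crossing, so we reckon that about 30.0% of its starting material stays unreacted. At 40.0 min it holds 29.4% starting material, its second substrate is down to 0.00674%, and its target stands at 65.4%.

The data are calculated from invented constants, and the scatter is random.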